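At 30 h the flask is to be read for the average length of its chains, and two chemists dispute how many chains it holds.

the same everywhere: J 0.40 M; Z 8.6 mol%

| charge | G | L | remark | time |
|---|---|---|---|---|
| maple | 0.040 M | 12 mM | run made earlier |  |
| birch | 0.040 M | 50 mM | run made earlier |  |
| flask | 0.0400 M | 25 mM |  | 30 h |

| run | time / h | X / % | J / % |
|---|---|---|---|
| maple | 1.50 | 0 | 87 |
| maple | 5.00 | 20 | 70 |
| maple | 8.00 | 38 | 52 |
| maple | 12.0 | 56 | 33 |
| maple | 20.0 | 78 | 7 |
| birch | 4.00 | 3 | 89 |
| birch | 8.00 | 3 | 88 |
| birch | 10.0 | 4 | 82 |
| birch | 15.0 | 5 | 81 |
| birch | 20.0 | 9 | 78 |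

(each reading ± 1.5 percentage points)

* whether the average number of monomer units in a chain (chains begun, living or dead) reaches 20 by 30 h (no / yes)
* average number of monomer units in a chain (chains begun, living or dead) at 30 h

- the average divides the monomer in chains by the number of chains begun, living and dead together
- the earlier runs do not show the number of chains; that part of a forecast is a guess

Both of us read the same loss: J plus X sums to about 88% in the earlier runs, which puts about 0.05 M of J aside early, near c_G = 0.0400 M. The forecast's maker takes that loss as chain starts, one chain to each G, and answers no with an average of 7.5, adding: “This chain count is a guess.”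

I object. The maple and birch runs charge the same G, yet at 20.0 h X reads 78% in maple against 9% in birch, and these runs differ in L, which the forecast itself sees titrating Z. So I count chain starts from Z. The surplus S, the charge of Z minus the charge of L, is for this flask 34.4 mM minus 25 mM, or 9.40 mM, less than c_G. On this view S is a ceiling on the chains begun, so the average stands at or above X divided by S. X at 47.0% of the J charged is then enough for an average of 20. The forecast's J near 22%, out of a balance near 88%, leaves more than that, so I say yes. The forecast's average, with S in place of c_G as the chain count, becomes 31.9, and in powers of ten our two chain counts stand 0.629 apart.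

    J + Q → X + Q, rate k1*[Q]*[J] (k = 9.77 L mol⁻¹ h⁻¹)
    J + Z → Q + X (k = 0.265 L mol⁻¹ h⁻¹)
    Z + L → D (k = 207 L mol⁻¹ h⁻¹)
    G + J → E (k = 5.74 L mol⁻¹ h⁻¹)

The flask gives yes, with an average of 39.1 at 30.0 h. The average passes 20 at 10.1 h, so before then it stands on the forecast's side of 20, as with the 7.34 at 3.00 h. At 30.0 h the flask holds D at 25.0 mM, and beside it the chains Q at 7.59 mM and unused Z at 1.81 mM, which together make 9.40 mM, the value of S. X at 74.2% over S gives a floor of 31.6, less than the 39.1 in the flask.

(The earlier runs and the new flask stem from a simulated flask for an exercise; the scatter is artificial.)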